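**Retrosynthetic overview**

- The strategy rests on the central benzene ring (chromene C4a, C5, C6, C7, C8, C8a). C4a carries chromene C4 and sits between C8a (bonded to the pyran oxygen O1) and C5 (bonded to C2 of the benzofuran), para to the C7 hydroxyl. The ring is therefore a masked 6-aryl-5-prenyl-2,4-dihydroxyphenyl 2-methylpropenyl ketone.
- Key disconnection: bonds C5–C6 and C4a–C8a. This gives a four-carbon 1,3-dioxygenated diene (C8a, C8, C7 and prenyl-bearing C6, from γ-prenylated methyl acetoacetate) and a two-carbon acetylenic ketone (C5, C4a) that carries the benzofuran and the Me2C=CH–C(=O) unit. The O1–C2 bond then follows by oxa-Michael closure.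
- The enynone is made by Sonogashira coupling of a 2-iodo-6-silyloxybenzofuran with 5-methylhex-4-en-1-yn-3-ol, followed by oxidation.
- Ring order: the benzofuran is bought intact; the central benzene ring ([4+2], aromatisation) and the pyranone ring (oxa-Michael) close in one pot; the pyranone becomes the 2H-pyran by silylation, reduction and dehydration; desilylation ends the route.

Key step: step 9

Remark on the chemistry: the target has no stereocentre, no stereogenic double bond and no configurationally stable axis (the benzofuran side of the biaryl bond carries only the ring oxygen and a C–H). It is achiral, so no enantioselective step is needed; the racemic sp3 centres formed on the way are all erased. Benzofuran-6-ol is taken as commercially available.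

**Route**

Step 1
Reactants: 1 methyl acetoacetate; 2 prenyl bromide (1-bromo-3-methylbut-2-ene)
Product: 4 methyl 7-methyl-3-oxooct-6-enoate, via sodium lithium dianion of methyl acetoacetate 3 (not isolated)
Conditions: NaH, THF, 0 °C; n-BuLi, 0 °C; then 2, 0 °C → rt; aq HCl
Reagents that add atoms: none
Why: γ-alkylation of the acetoacetate dianion, whose more basic terminal carbanion attacks the primary allylic bromide by SN2 and leaves the α-position untouched.

Step 2
Reactants: 4 methyl 7-methyl-3-oxooct-6-enoate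
Product: 5 methyl 7-methyl-3-(trimethylsilyloxy)octa-2,6-dienoate
Conditions: TMSCl, Et3N, toluene, rt; filtration under argon, concentration
Reagents that add atoms: chlorotrimethylsilane, C[Si](C)(C)Cl
Why: soft enolisation and O-silylation of the strongly enolised β-keto ester gives the silyl enol ether; its C2=C3 geometry does not matter for the next step.

Step 3
Reactants: 5 methyl 7-methyl-3-(trimethylsilyloxy)octa-2,6-dienoate
Product: 7 (3Z)-1-methoxy-7-methyl-1,3-bis(trimethylsilyloxy)octa-1,3,6-triene, via lithium (3Z)-1-methoxy-7-methyl-3-(trimethylsilyloxy)octa-1,3,6-trien-1-olate 6 (not isolated)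
Conditions: LDA (commercial solution), THF, −78 °C; TMSCl, −78 °C → rt; hexane, filtration; used crude and at once
Reagents that add atoms: chlorotrimethylsilane, C[Si](C)(C)Cl
Why: kinetic γ-deprotonation of the vinylogous ester and O-silylation of the ester dienolate give the 1-alkoxy-1,3-bis(silyloxy)diene; the 3Z isomer (chain trans to C2, outside the s-cis diene) is expected to predominate, and the ketene acetal geometry is irrelevant.

Step 4
Reactants: 8 benzofuran-6-ol
Product: 9 6-(triisopropylsilyloxy)benzofuran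
Conditions: TIPSCl, imidazole, DMF, rt
Reagents that add atoms: chlorotriisopropylsilane, CC(C)[Si](Cl)(C(C)C)C(C)C
Why: imidazole-mediated silylation of the phenol; the bulky TIPS ether withstands n-BuLi, Pd/Cu, MnO2, heat, dilute acid and amine in the steps that follow.

Step 5
Reactants: 9 6-(triisopropylsilyloxy)benzofuran
Product: 11 2-iodo-6-(triisopropylsilyloxy)benzofuran, via 2-lithio-6-(triisopropylsilyloxy)benzofuran 10 (not isolated)
Conditions: n-BuLi, THF, −78 °C; I2, THF, −78 °C → rt; aq Na2S2O3
Reagents that add atoms: iodine, II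
Why: directed deprotonation at C2, the most acidic C–H of benzofuran (the bulky silyl ether is a poor ortho-director), followed by iodinolysis of the heteroaryllithium.

Step 6
Reactants: 12 3-methylbut-2-enal; 13 ethynylmagnesium bromide
Product: 14 5-methylhex-4-en-1-yn-3-ol (racemic)
Conditions: THF, 0 °C; aq NH4Cl
Reagents that add atoms: none
Why: 1,2-addition of the hard alkynyl Grignard reagent to the enal, whose β,β-disubstituted terminus blocks conjugate addition; the carbinol centre forms racemic and is erased in step 8.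

Step 7
Reactants: 11 2-iodo-6-(triisopropylsilyloxy)benzofuran; 14 5-methylhex-4-en-1-yn-3-ol
Product: 15 5-methyl-1-[6-(triisopropylsilyloxy)benzofuran-2-yl]hex-4-en-1-yn-3-ol (racemic)
Conditions: PdCl2(PPh3)2 (cat.), CuI (cat.), Et3N, THF, rt
Reagents that add atoms: none
Why: Sonogashira coupling of a heteroaryl iodide with a terminal alkyne at room temperature, which tolerates the free secondary alcohol and the silyl ether.

Step 8
Reactants: 15 5-methyl-1-[6-(triisopropylsilyloxy)benzofuran-2-yl]hex-4-en-1-yn-3-ol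
Product: 16 5-methyl-1-[6-(triisopropylsilyloxy)benzofuran-2-yl]hex-4-en-1-yn-3-one
Conditions: activated MnO2 (excess), CH2Cl2, rt
Reagents that add atoms: none
Why: MnO2 oxidation of an alcohol that is both propargylic and allylic, under neutral conditions that spare the silyl ether and the alkene, gives the cross-conjugated enynone.

Step 9
Reactants: 7 (3Z)-1-methoxy-7-methyl-1,3-bis(trimethylsilyloxy)octa-1,3,6-triene (3 equiv); 16 5-methyl-1-[6-(triisopropylsilyloxy)benzofuran-2-yl]hex-4-en-1-yn-3-one
Product: 19 7-hydroxy-2,2-dimethyl-6-(3-methylbut-2-enyl)-5-[6-(triisopropylsilyloxy)benzofuran-2-yl]chroman-4-one, via 1-{6-methoxy-3-(3-methylbut-2-enyl)-2-[6-(triisopropylsilyloxy)benzofuran-2-yl]-4,6-bis(trimethylsilyloxy)cyclohexa-1,4-dien-1-yl}-3-methylbut-2-en-1-one 17 (not isolated), via 1-{2,4-dihydroxy-5-(3-methylbut-2-enyl)-6-[6-(triisopropylsilyloxy)benzofuran-2-yl]phenyl}-3-methylbut-2-en-1-one 18 (not isolated)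
Conditions: toluene, 120 °C, sealed tube, no Lewis acid; cool, THF/H2O, p-TsOH·H2O (cat.), rt; then Et3N (0.5 equiv), rt → 40 °C
Reagents that add atoms: none
Why: The electron-rich diene 7 and the acetylenic ketone 16 combine in a polarity-matched, asynchronous thermal Diels–Alder reaction in which the nucleophilic, prenyl-bearing diene C4 bonds to the alkyne carbon β to the ketone (the benzofuranyl carbon) and the ketene-acetal carbon C1 bonds to the α-carbon, giving cyclohexa-1,4-diene 17. Mild aqueous acid then collapses the mixed methyl silyl ketal with loss of methanol, aromatises the ring and removes both TMS groups to unveil resorcinol ketone 18, whose only hydroxyl ortho to the acyl group adds to the β,β-dimethyl enone once Et3N is present. The closest known reaction types are the Diels–Alder benzannulation of 1-alkoxy-1,3-bis(silyloxy)-1,3-dienes with acetylenic esters and ketones to 6-substituted 2,4-dihydroxyaryl carbonyl compounds, and the base-mediated cyclisation of o-hydroxyaryl 2-methylpropenyl ketones to 2,2-dimethylchroman-4-ones; here they are run in one pot. The benzene ring closes by [4+2] cycloaddition (bonds C5–C6 and C4a–C8a) followed by eliminative aromatisation, and the pyranone ring closes by 6-endo-trig oxa-Michael addition (bond O1–C2), which also relieves the twist of the di-ortho-substituted ketone. No stereocentre survives: the two sp3 ring carbons of 17 form without control and are erased on aromatisation. The step needs three selectivities: the orientation that puts prenyl next to benzofuranyl (from the matched polarity of diene C4 and the β-alkyne carbon, with the slim alkyne and the 3Z diene letting the crowded bond form), reaction at the alkyne rather than at the enone C=C or the carbonyl (from the inert β,β-dimethyl enone and the absence of Lewis acid, which would favour carbonyl-based [3+3] condensation), and pyranone closure by the correct oxygen (only one hydroxyl is ortho to the acyl group).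

Step 10
Reactants: 19 7-hydroxy-2,2-dimethyl-6-(3-methylbut-2-enyl)-5-[6-(triisopropylsilyloxy)benzofuran-2-yl]chroman-4-one
Product: 20 7-(tert-butyldimethylsilyloxy)-2,2-dimethyl-6-(3-methylbut-2-enyl)-5-[6-(triisopropylsilyloxy)benzofuran-2-yl]chroman-4-one
Conditions: TBSCl, imidazole, DMF, rt
Reagents that add atoms: tert-butylchlorodimethylsilane, CC(C)(C)[Si](C)(C)Cl
Why: imidazole-mediated silylation of the remaining phenol, which would otherwise deactivate the para ketone as a phenoxide and open quinone-methide pathways at the carbinol stage.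

Step 11
Reactants: 20 7-(tert-butyldimethylsilyloxy)-2,2-dimethyl-6-(3-methylbut-2-enyl)-5-[6-(triisopropylsilyloxy)benzofuran-2-yl]chroman-4-one
Product: 21 7-(tert-butyldimethylsilyloxy)-2,2-dimethyl-6-(3-methylbut-2-enyl)-5-[6-(triisopropylsilyloxy)benzofuran-2-yl]chroman-4-ol (racemic)
Conditions: DIBAL-H, CH2Cl2, −78 °C; aq Rochelle salt
Reagents that add atoms: none
Why: 1,2-hydride reduction of the aryl ketone under aprotic, low-temperature conditions that spare both aryl silyl ethers (the 7-silyl ether para to the ketone is labile to alkoxide); the new carbinol centre is racemic and is erased in step 12.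

Step 12
Reactants: 21 7-(tert-butyldimethylsilyloxy)-2,2-dimethyl-6-(3-methylbut-2-enyl)-5-[6-(triisopropylsilyloxy)benzofuran-2-yl]chroman-4-ol
Product: 22 tert-butyl{[2,2-dimethyl-6-(3-methylbut-2-enyl)-5-[6-(triisopropylsilyloxy)benzofuran-2-yl]-2H-chromen-7-yl]oxy}dimethylsilane (bis-silylated cathafuran C)
Conditions: PPTS (cat.), toluene, 4 Å MS, 70 °C, dilute
Reagents that add atoms: none
Why: acid-catalysed E1 dehydration through a benzylic cation stabilised by the para silyloxy group and the ortho ring oxygen, so a weak acid suffices and the prenyl alkene and both silyl ethers survive, giving the conjugated 2H-chromene.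

Step 13
Reactants: 22 bis-silylated cathafuran C
Product: 23 cathafuran C, 5-(6-hydroxybenzofuran-2-yl)-2,2-dimethyl-6-(3-methylbut-2-enyl)-2H-chromen-7-ol
Conditions: TBAF, AcOH, THF, 0 °C → rt
Reagents that add atoms: none
Why: fluoride cleavage of both aryl silyl ethers driven by the strong Si–F bond; acetic acid buffering keeps the phenoxide concentration low and protects the electron-rich chromene.

**Compound list**

1 | methyl acetoacetate | CC(=O)CC(=O)OC | starting material
2 | prenyl bromide (1-bromo-3-methylbut-2-ene) | CC(C)=CCBr | starting material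
3 | sodium lithium dianion of methyl acetoacetate | [Na+].[Li+].[O-]C(=C)C=C([O-])OC | intermediate (not isolated)
4 | methyl 7-methyl-3-oxooct-6-enoate | COC(=O)CC(=O)CCC=C(C)C | intermediate
5 | methyl 7-methyl-3-(trimethylsilyloxy)octa-2,6-dienoate (C2=C3 isomer mixture) | COC(=O)C=C(O[Si](C)(C)C)CCC=C(C)C | intermediate
6 | lithium (3Z)-1-methoxy-7-methyl-3-(trimethylsilyloxy)octa-1,3,6-trien-1-olate | [Li+].COC([O-])=C/C(O[Si](C)(C)C)=C/CC=C(C)C | intermediate (not isolated)
7 | (3Z)-1-methoxy-7-methyl-1,3-bis(trimethylsilyloxy)octa-1,3,6-triene | COC(O[Si](C)(C)C)=C/C(O[Si](C)(C)C)=C/CC=C(C)C | intermediate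
8 | benzofuran-6-ol | Oc1ccc2ccoc2c1 | starting material
9 | 6-(triisopropylsilyloxy)benzofuran | CC(C)[Si](Oc1ccc2ccoc2c1)(C(C)C)C(C)C | intermediate
10 | 2-lithio-6-(triisopropylsilyloxy)benzofuran | [Li]c1cc2ccc(O[Si](C(C)C)(C(C)C)C(C)C)cc2o1 | intermediate (not isolated)
11 | 2-iodo-6-(triisopropylsilyloxy)benzofuran | Ic1cc2ccc(O[Si](C(C)C)(C(C)C)C(C)C)cc2o1 | intermediate
12 | 3-methylbut-2-enal | CC(C)=CC=O | starting material
13 | ethynylmagnesium bromide | C#C[Mg]Br | starting material
14 | 5-methylhex-4-en-1-yn-3-ol (racemic) | CC(C)=CC(O)C#C | intermediate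
15 | 5-methyl-1-[6-(triisopropylsilyloxy)benzofuran-2-yl]hex-4-en-1-yn-3-ol (racemic) | CC(C)=CC(O)C#Cc1cc2ccc(O[Si](C(C)C)(C(C)C)C(C)C)cc2o1 | intermediate
16 | 5-methyl-1-[6-(triisopropylsilyloxy)benzofuran-2-yl]hex-4-en-1-yn-3-one | CC(C)=CC(=O)C#Cc1cc2ccc(O[Si](C(C)C)(C(C)C)C(C)C)cc2o1 | intermediate
17 | 1-{6-methoxy-3-(3-methylbut-2-enyl)-2-[6-(triisopropylsilyloxy)benzofuran-2-yl]-4,6-bis(trimethylsilyloxy)cyclohexa-1,4-dien-1-yl}-3-methylbut-2-en-1-one (diastereomer mixture, racemic) | COC1(O[Si](C)(C)C)C=C(O[Si](C)(C)C)C(CC=C(C)C)C(c2cc3ccc(O[Si](C(C)C)(C(C)C)C(C)C)cc3o2)=C1C(=O)C=C(C)C | intermediate (not isolated)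
18 | 1-{2,4-dihydroxy-5-(3-methylbut-2-enyl)-6-[6-(triisopropylsilyloxy)benzofuran-2-yl]phenyl}-3-methylbut-2-en-1-one | CC(C)=CCc1c(O)cc(O)c(C(=O)C=C(C)C)c1-c1cc2ccc(O[Si](C(C)C)(C(C)C)C(C)C)cc2o1 | intermediate (not isolated)
19 | 7-hydroxy-2,2-dimethyl-6-(3-methylbut-2-enyl)-5-[6-(triisopropylsilyloxy)benzofuran-2-yl]chroman-4-one | CC(C)=CCc1c(O)cc2c(c1-c1cc3ccc(O[Si](C(C)C)(C(C)C)C(C)C)cc3o1)C(=O)CC(C)(C)O2 | intermediate
20 | 7-(tert-butyldimethylsilyloxy)-2,2-dimethyl-6-(3-methylbut-2-enyl)-5-[6-(triisopropylsilyloxy)benzofuran-2-yl]chroman-4-one | CC(C)=CCc1c(O[Si](C)(C)C(C)(C)C)cc2c(c1-c1cc3ccc(O[Si](C(C)C)(C(C)C)C(C)C)cc3o1)C(=O)CC(C)(C)O2 | intermediate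
21 | 7-(tert-butyldimethylsilyloxy)-2,2-dimethyl-6-(3-methylbut-2-enyl)-5-[6-(triisopropylsilyloxy)benzofuran-2-yl]chroman-4-ol (racemic) | CC(C)=CCc1c(O[Si](C)(C)C(C)(C)C)cc2c(c1-c1cc3ccc(O[Si](C(C)C)(C(C)C)C(C)C)cc3o1)C(O)CC(C)(C)O2 | intermediate
22 | bis-silylated cathafuran C (7-OTBS, benzofuran 6-OTIPS) | CC(C)=CCc1c(O[Si](C)(C)C(C)(C)C)cc2c(c1-c1cc3ccc(O[Si](C(C)C)(C(C)C)C(C)C)cc3o1)C=CC(C)(C)O2 | intermediate
23 | cathafuran C | CC(C)=CCc1c(O)cc2c(c1-c1cc3ccc(O)cc3o1)C=CC(C)(C)O2 | target

**Summary**

Total step count: 13.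
Longest linear sequence: 9 steps (from benzofuran-6-ol 8: steps 4, 5, 7, 8, 9, 10, 11, 12, 13).

**Steps most likely to fail**

1. Step 9. The cycloaddition at the internal, donor-substituted triple bond may be slower than thermal decay of the diene (silyl migration, hydrolysis, oligomerisation). The crowded bond between the prenyl-bearing and the aryl-bearing carbon may also fail to form, or open-chain Michael-type addition may take over.
   Fallback: put a slim, activating alkynyl group on the dienophile in place of the benzofuran and build the benzofuran after the benzannulation. It sets out from aldehyde 12 and diene 7 and comes back at 19.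
   - Commercial 1,4-bis(trimethylsilyl)buta-1,3-diyne would be mono-desilylated with MeLi·LiBr (THF, −78 °C → rt) and the lithium diynide added to 12 to give 7-methyl-1-(trimethylsilyl)oct-6-ene-1,3-diyn-5-ol F1.
   - MnO2 (CH2Cl2, rt) would give 7-methyl-1-(trimethylsilyl)oct-6-ene-1,3-diyn-5-one F2.
   - Heating F2 with 7 as in step 9 should give, at the ynone triple bond, 1-{6-methoxy-3-(3-methylbut-2-enyl)-4,6-bis(trimethylsilyloxy)-2-[(trimethylsilyl)ethynyl]cyclohexa-1,4-dien-1-yl}-3-methylbut-2-en-1-one F3.
   - The same acid treatment would give 1-{2,4-dihydroxy-5-(3-methylbut-2-enyl)-6-[(trimethylsilyl)ethynyl]phenyl}-3-methylbut-2-en-1-one F4, and Et3N would close it to 7-hydroxy-2,2-dimethyl-6-(3-methylbut-2-enyl)-5-[(trimethylsilyl)ethynyl]chroman-4-one F5.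
   - K2CO3/MeOH (0 °C) would free 5-ethynyl-7-hydroxy-2,2-dimethyl-6-(3-methylbut-2-enyl)chroman-4-one F6.
   - Commercial 4-iodoresorcinol, silylated at its less hindered hydroxyl (TIPSCl, imidazole, CH2Cl2, 0 °C), would give 2-iodo-5-(triisopropylsilyloxy)phenol F7.
   - Sonogashira coupling of F6 with F7 (PdCl2(PPh3)2, CuI, Et3N, DMF, 60 °C), with 5-endo-dig closure of the o-alkynylphenol in the same pot, should give 19.

2. Step 3. γ-Deprotonation may be incomplete, silylation may occur at carbon, the diene may hydrolyse back to the keto ester on handling, or the 3E geometry (which cannot reach the s-cis conformation) may form in quantity.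
   Fallback: use a cyclic acetonide equivalent of the diene, in which the tied-back ring oxygen and allylic strain with the ring C5–H fix the exocyclic alkene geometry. It sets out from prenyl bromide 2 and comes back at 18, which closes to 19 as in step 9.
   - Commercial 2,2,6-trimethyl-4H-1,3-dioxin-4-one would be γ-alkylated (LDA, THF/DMPU, −78 °C, then 2) to 2,2-dimethyl-6-(4-methylpent-3-en-1-yl)-4H-1,3-dioxin-4-one F8.
   - LDA/TMSCl (−78 °C) would give trimethyl{[(6Z)-2,2-dimethyl-6-(4-methylpent-3-en-1-ylidene)-6H-1,3-dioxin-4-yl]oxy}silane F9.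
   - Heating F9 with 16 in toluene should give the bicyclic acetonide cycloadduct F10 with the same orientation.
   - Dilute acid would make F10 lose acetone and the TMS group and aromatise to 18; Et3N then gives 19.

3. Step 12. Ionisation of the carbinol under acid may lead to capture of the benzylic cation by C3 of the neighbouring benzofuran (fluorene-type Friedel–Crafts closure), to dimerisation of the electron-rich chromene, to cyclisation or migration of the prenyl group, or to partial loss of a silyl ether.
   Fallback: avoid the cation and reach the alkene by reduction of an enol triflate. It sets out from ketone 20 (in place of steps 11 and 12) and comes back at 22.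
   - KHMDS and PhNTf2 (THF, −78 °C) would give 7-(tert-butyldimethylsilyloxy)-2,2-dimethyl-6-(3-methylbut-2-enyl)-5-[6-(triisopropylsilyloxy)benzofuran-2-yl]-2H-chromen-4-yl trifluoromethanesulfonate F11.
   - Palladium-catalysed formate reduction (Pd(OAc)2, PPh3, Et3N, HCO2H, DMF, 60 °C) should give 22.

**Further compounds**

F1 | step 9 | 7-methyl-1-(trimethylsilyl)oct-6-ene-1,3-diyn-5-ol (racemic) | CC(C)=CC(O)C#CC#C[Si](C)(C)C
F2 | step 9 | 7-methyl-1-(trimethylsilyl)oct-6-ene-1,3-diyn-5-one | CC(C)=CC(=O)C#CC#C[Si](C)(C)C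
F3 | step 9 | 1-{6-methoxy-3-(3-methylbut-2-enyl)-4,6-bis(trimethylsilyloxy)-2-[(trimethylsilyl)ethynyl]cyclohexa-1,4-dien-1-yl}-3-methylbut-2-en-1-one (not isolated) | COC1(O[Si](C)(C)C)C=C(O[Si](C)(C)C)C(CC=C(C)C)C(C#C[Si](C)(C)C)=C1C(=O)C=C(C)C
F4 | step 9 | 1-{2,4-dihydroxy-5-(3-methylbut-2-enyl)-6-[(trimethylsilyl)ethynyl]phenyl}-3-methylbut-2-en-1-one (not isolated) | CC(C)=CCc1c(O)cc(O)c(C(=O)C=C(C)C)c1C#C[Si](C)(C)C
F5 | step 9 | 7-hydroxy-2,2-dimethyl-6-(3-methylbut-2-enyl)-5-[(trimethylsilyl)ethynyl]chroman-4-one | CC(C)=CCc1c(O)cc2c(c1C#C[Si](C)(C)C)C(=O)CC(C)(C)O2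
F6 | step 9 | 5-ethynyl-7-hydroxy-2,2-dimethyl-6-(3-methylbut-2-enyl)chroman-4-one | CC(C)=CCc1c(O)cc2c(c1C#C)C(=O)CC(C)(C)O2
F7 | step 9 | 2-iodo-5-(triisopropylsilyloxy)phenol | CC(C)[Si](Oc1ccc(I)c(O)c1)(C(C)C)C(C)C
F8 | step 3 | 2,2-dimethyl-6-(4-methylpent-3-en-1-yl)-4H-1,3-dioxin-4-one | CC(C)=CCCC1=CC(=O)OC(C)(C)O1
F9 | step 3 | trimethyl{[(6Z)-2,2-dimethyl-6-(4-methylpent-3-en-1-ylidene)-6H-1,3-dioxin-4-yl]oxy}silane | CC(C)=CC/C=C1/C=C(O[Si](C)(C)C)OC(C)(C)O1
F10 | step 3 | bicyclic acetonide cycloadduct of F9 and 16 (not isolated, racemic diastereomer mixture) | CC(C)=CCC1C(c2cc3ccc(O[Si](C(C)C)(C(C)C)C(C)C)cc3o2)=C(C(=O)C=C(C)C)C2(O[Si](C)(C)C)C=C1OC(C)(C)O2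
F11 | step 12 | 7-(tert-butyldimethylsilyloxy)-2,2-dimethyl-6-(3-methylbut-2-enyl)-5-[6-(triisopropylsilyloxy)benzofuran-2-yl]-2H-chromen-4-yl trifluoromethanesulfonate | CC(C)=CCc1c(O[Si](C)(C)C(C)(C)C)cc2c(c1-c1cc3ccc(O[Si](C(C)C)(C(C)C)C(C)C)cc3o1)C(OS(=O)(=O)C(F)(F)F)=CC(C)(C)O2
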